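**Plan**

- Structural handle: the tetrahydrofuran is four carbons in a row (δ-carbon = lactone O–CH, carbinol carbon, benzylic carbon, γ-carbon = furan O–CH) closed by one oxygen. Without that oxygen the four carbons are a cyclobutanone fused to the γ–δ bond of the six-membered oxygen ring, and a γ=δ enol ether in that ring is the matching ketenophile.
- Retrosynthetic cuts, in order: lactone/lactol oxidation level at the acyl carbon; benzylic C–O bond of the tetrahydrofuran; benzylic C–phenyl bond; carbinol C–OH bond; ring O–γ-carbon bond (oxygen insertion); the γ-C–C(=O) and δ-C–CCl2 bonds of the cyclobutanone; the two Diels–Alder bonds of the bicyclo[2.2.2]octene.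
- Forward order: bicyclooctene plus δ-lactone ring (Diels–Alder) → enol lactone → 2-acetoxy-dihydropyran → cyclobutanone ([2+2]) → γ-lactone (Baeyer–Villiger) → lactone opened by phenyl addition → tetrahydrofuran closed at the benzylic carbon → δ-lactone restored.
- Stereochemistry: the isopropyl centre of (R)-α-phellandrene steers the Diels–Alder face (anti) and, with endo addition, fixes the four new cage centres. The cage then sends the ketene (γ, δ) and the oxaziridine (carbinol) to the convex face. Baeyer–Villiger migrates with retention. The benzylic centre is set trans to the carbinol in an SN1 ring closure.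

Key step: step 5

Assumption: acetal and lactol carbons are drawn as the anomer expected from exo attack or left undefined, since all anomers converge on the lactone; 5 is drawn open-chain although it equilibrates with its cyclic 6-hydroxy lactone.

Labels used below: α = ring-fusion CH next to the acyl/acetal carbon, β = the other ring-fusion CH, γ and δ as defined above. Bicyclooctene numbering: C1/C4 bridgeheads, C2 methyl-bearing alkene carbon, C5 isopropyl-bearing carbon, oxygen ring fused at C7(β)–C8(α).

**Route**

Step 1
Reactants: 1 (R)-(−)-α-phellandrene; 2 5,6-dihydro-2H-pyran-2-one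
Product: 3 endo cis-fused Diels–Alder δ-lactone
Conditions: Me2AlCl (20 mol %), 1 (2 equiv), CH2Cl2, −20 °C → rt
Reagents that add atoms: none
Why: Lewis-acid-catalysed Diels–Alder reaction in which the lactone β-carbon bonds to the diene terminus next to the methyl-bearing carbon ("para" orientation), the dienophile adds anti to the isopropyl group with the carbonyl endo, so the single stereocentre of 1 sets the four new ones, and the alkylaluminium halide also scavenges protons that would isomerise 1.

Step 2
Reactants: 3 endo cis-fused Diels–Alder δ-lactone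
Product: 5 aldehyde acid, via lithium hydroxy carboxylate 4 (not isolated)
Conditions: LiOH·H2O (1.05 equiv), THF/H2O, rt; evaporate; 2-iodoxybenzoic acid (IBX, 1.5 equiv), DMSO, rt; 1 M HCl to pH 3
Reagents that add atoms: lithium hydroxide, [Li+].[OH-]
Why: Saponification opens the δ-lactone to a carboxylate that cannot relactonise, and IBX oxidation of the freed primary alcohol should stop at the aldehyde in DMSO; no stereocentre is touched and any relactonised 3 can be recycled.

Step 3
Reactants: 5 aldehyde acid
Product: 6 cis-fused enol lactone (3,4-dihydro-2H-pyran-2-one)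
Conditions: Ac2O, NaOAc (0.2 equiv), 120 °C
Reagents that add atoms: none
Why: Classical enol lactonisation of a δ-aldehydo acid (mixed anhydride, then O-acylation of the aldehyde enol) should place the C=C exactly between the future δ- and γ-carbons.

Step 4
Reactants: 6 cis-fused enol lactone
Product: 8 endo-2-acetoxy-3,4-dihydro-2H-pyran, via aluminium hemiacetal 7 (not isolated)
Conditions: i-Bu2AlH (1.2 equiv), CH2Cl2, −78 °C; then pyridine, DMAP, Ac2O, −78 → −20 °C; aq. potassium sodium tartrate
Reagents that add atoms: acetic anhydride, CC(=O)OC(C)=O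
Why: Rychnovsky reductive acetylation: the cyclic aluminium hemiacetal should persist at −78 °C, as in hydride reductions of dihydrocoumarins to lactols, and is acylated before it can open to the dialdehyde; hydride enters from the open exo face, so the acetoxy group ends endo, a centre that is erased later.

Step 5
Reactants: 8 endo-2-acetoxy-3,4-dihydro-2H-pyran; 9 trichloroacetyl chloride
Product: 11 cis-fused α,α-dichlorocyclobutanone, via dichloroketene 10 (not isolated)
Conditions: Cl3CCOCl (2 equiv, slow addition), Zn–Cu couple (3 equiv), Et2O/DME, rt, ultrasound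
Reagents that add atoms: none
Why: Zinc dehalogenation of 9 gives dichloroketene, which should add to the enol ether in a concerted, asynchronous [π2s + π2a] cycloaddition: the nucleophilic γ-carbon bonds to the ketene carbonyl carbon and the developing oxocarbenium δ-carbon is captured by the CCl2 terminus. This is the standard dichloroketene cycloaddition to dihydropyrans and glycals. The four-membered ring closes by intermolecular [2+2] cycloaddition, both new bonds going to the same face of the C=C, hence cis fusion to the oxygen ring. The γ- and δ-stereocentres are set together by the face of approach: the ketene comes to the convex face, the one bearing the β-hydrogen and turned away from the bicyclooctene cage, while the endo acetoxy group sits on the other face. The step needs regio-, chemo- and face-selectivity: enol ether polarity fixes the orientation, the electron-rich enol ether outcompetes the shielded trisubstituted alkene, the cage blocks the concave face, and DME ties up ZnCl2 so that the acyl acetal and the product survive.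

Step 6
Reactants: 11 cis-fused α,α-dichlorocyclobutanone
Product: 12 cis-fused cyclobutanone
Conditions: Zn dust (6 equiv), AcOH, rt
Reagents that add atoms: none
Why: Zinc/acetic acid reductive dechlorination of dichloroketene adducts is routine and is placed here because β-elimination of the ring oxygen from the zinc enolate would give a strained cyclobutenone, whereas the same reduction on the later lactone could eliminate to a butenolide.

Step 7
Reactants: 12 cis-fused cyclobutanone
Product: 13 γ-lactone with anomeric acetate
Conditions: 30% aq. H2O2, AcOH, 0–5 °C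
Reagents that add atoms: hydrogen peroxide, OO
Why: Strain-driven Baeyer–Villiger oxidation with H2O2/AcOH, the conditions used for alkene-containing cyclobutanones, should spare the shielded alkene and migrate the more substituted γ-carbon with retention, so the new ring oxygen sits on the γ-carbon on the convex face.

Step 8
Reactants: 13 γ-lactone with anomeric acetate
Product: 14 γ-lactone methyl acetal
Conditions: CSA (10 mol %), MeOH, rt
Reagents that add atoms: methanol, CO
Why: Acid-catalysed solvolysis of the anomeric acetate through the cyclic oxocarbenium ion (Fischer-type glycosidation, methanol entering mainly from the exo face) replaces the base-labile acyl acetal by a methyl acetal that tolerates the enolate, hydride and Grignard steps.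

Step 9
Reactants: 14 γ-lactone methyl acetal
Product: 16 α-hydroxy γ-lactone, via potassium enolate 15 (not isolated)
Conditions: KN(SiMe3)2 (1.15 equiv), THF, −78 °C; then 3-phenyl-2-(phenylsulfonyl)oxaziridine (1.5 equiv), −78 °C; sat. NH4Cl
Reagents that add atoms: 3-phenyl-2-(phenylsulfonyl)oxaziridine, O=S(=O)(c1ccccc1)N1OC1c1ccccc1
Why: Davis oxidation of the lactone enolate: at −78 °C β-alkoxy lactone enolates, as in 2-deoxyribonolactone chemistry, are trapped faster than they eliminate, and the oxaziridine should approach the convex face anti to the neighbouring C–O bond, placing the hydroxyl trans to the ring oxygen on the δ-carbon as the target requires.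

Step 10
Reactants: 16 α-hydroxy γ-lactone
Product: 17 hydroxy lactol (anomeric mixture)
Conditions: i-Bu2AlH (2.5 equiv), CH2Cl2, −78 °C; aq. potassium sodium tartrate
Reagents that add atoms: none
Why: Low-temperature i-Bu2AlH reduction of a γ-lactone stops at the lactol because the tetrahedral aluminate does not collapse; the first equivalent is consumed by the free hydroxyl, the acetal and alkene are inert, and the new anomeric centre is inconsequential.

Step 11
Reactants: 17 hydroxy lactol; 18 phenylmagnesium bromide
Product: 19 benzylic triol (both benzylic epimers)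
Conditions: PhMgBr (4 equiv), THF, 0 °C → rt; sat. NH4Cl
Reagents that add atoms: none
Why: Grignard addition to the open hydroxy-aldehyde form of a lactol is a standard route to 1-aryl-1,4-diols, and the configuration of the new benzylic carbinol need not be controlled because the next step passes through the benzylic cation.

Step 12
Reactants: 19 benzylic triol
Product: 21 phenyltetrahydrofuran lactol, via tetrahydrofuran methyl acetal 20 (not isolated)
Conditions: TsOH·H2O (0.3 equiv), 1,4-dioxane, 60 °C; then H2O (dioxane/H2O 4:1), 60 °C
Reagents that add atoms: water, O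
Why: Acid-catalysed dehydrative cycloetherification of a 1-aryl-1,4-diol (SN1, five-membered ring closure of the γ-hydroxyl onto the benzylic cation) should place phenyl trans to the neighbouring hydroxyl, the arrangement favoured by least eclipsing in the closing ring and reachable by re-ionisation of the benzylic ether, and the added water then hydrolyses the methyl acetal to the lactol.

Step 13
Reactants: 21 phenyltetrahydrofuran lactol
Product: 22 CNP0249919.1 (target)
Conditions: Ag2CO3 on Celite (5 equiv), toluene, 90 °C
Reagents that add atoms: none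
Why: Fetizon oxidation converts lactols to lactones much faster than it oxidises secondary alcohols, so the δ-lactone should be restored without touching the hindered carbinol, the benzylic ether or the alkene.

**Compound list**

1 | (R)-(−)-α-phellandrene, (5R)-5-isopropyl-2-methylcyclohexa-1,3-diene | CC1=CC[C@@H](C=C1)C(C)C | starting material
2 | 5,6-dihydro-2H-pyran-2-one | O=C1OCCC=C1 | starting material
3 | Diels–Alder δ-lactone: 2-methyl-5-isopropylbicyclo[2.2.2]oct-2-ene cis-fused at C7–C8 to tetrahydropyran-2-one (C=O carbon on C8), lactone ring endo (under the C=C), isopropyl syn to the C=C | CC1=C[C@@H]2[C@@H]3C(=O)OCC[C@@H]3[C@H]1C[C@@H]2C(C)C | intermediate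
4 | lithium carboxylate of the ring-opened hydroxy acid: cis,endo C8-carboxylate and C7-(2-hydroxyethyl) (not isolated) | CC1=C[C@@H]2[C@H](C(=O)[O-])[C@H](CCO)[C@H]1C[C@@H]2C(C)C.[Li+] | intermediate
5 | aldehyde acid: cis,endo C8-carboxylic acid and C7-(2-oxoethyl) | CC1=C[C@@H]2[C@H](C(=O)O)[C@H](CC=O)[C@H]1C[C@@H]2C(C)C | intermediate
6 | enol lactone: 3,4-dihydro-2H-pyran-2-one cis-fused (endo) to the bicyclooctene, C=C between δ- and γ-carbons | CC1=C[C@@H]2[C@@H]3C(=O)OC=C[C@@H]3[C@H]1C[C@@H]2C(C)C | intermediate
7 | diisobutylaluminium hemiacetal of 6, O–Al endo (not isolated) | CC1=C[C@@H]2[C@@H]3[C@H](O[Al](CC(C)C)CC(C)C)OC=C[C@@H]3[C@H]1C[C@@H]2C(C)C | intermediate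
8 | 2-acetoxy-3,4-dihydro-2H-pyran cis-fused to the bicyclooctene, acetoxy endo (key-step precursor) | CC1=C[C@@H]2[C@@H]3[C@H](OC(C)=O)OC=C[C@@H]3[C@H]1C[C@@H]2C(C)C | intermediate
9 | trichloroacetyl chloride | ClC(Cl)(Cl)C(Cl)=O | starting material
10 | dichloroketene (not isolated) | O=C=C(Cl)Cl | intermediate
11 | α,α-dichlorocyclobutanone cis-fused to the oxygen ring on its convex face: C=O carbon on the γ-carbon, CCl2 on the δ-carbon | CC1=C[C@@H]2[C@@H]3[C@H](OC(C)=O)O[C@@H]4[C@@H](C(=O)C4(Cl)Cl)[C@@H]3[C@H]1C[C@@H]2C(C)C | intermediate
12 | dechlorinated cis-fused cyclobutanone | CC1=C[C@@H]2[C@@H]3[C@H](OC(C)=O)O[C@@H]4[C@@H](C(=O)C4)[C@@H]3[C@H]1C[C@@H]2C(C)C | intermediate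
13 | γ-lactone (ring O on γ-carbon, CH2 on δ-carbon) cis-fused to the 2-acetoxytetrahydropyran | CC1=C[C@@H]2[C@@H]3[C@H](OC(C)=O)O[C@H]4CC(=O)O[C@H]4[C@@H]3[C@H]1C[C@@H]2C(C)C | intermediate
14 | γ-lactone methyl acetal (methoxy exo; anomer inconsequential) | CC1=C[C@@H]2[C@@H]3[C@@H](OC)O[C@H]4CC(=O)O[C@H]4[C@@H]3[C@H]1C[C@@H]2C(C)C | intermediate
15 | potassium enolate of 14 (not isolated) | CC1=C[C@@H]2[C@@H]3[C@@H](OC)O[C@H]4C=C([O-])O[C@H]4[C@@H]3[C@H]1C[C@@H]2C(C)C.[K+] | intermediate
16 | α-hydroxy γ-lactone, hydroxyl on the convex face, trans to the ring oxygen on the δ-carbon | CC1=C[C@@H]2[C@@H]3[C@@H](OC)O[C@H]4[C@H](O)C(=O)O[C@H]4[C@@H]3[C@H]1C[C@@H]2C(C)C | intermediate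
17 | hydroxy lactol (anomeric mixture) | CC1=C[C@@H]2[C@@H]3[C@@H](OC)O[C@H]4[C@H](O)C(O)O[C@H]4[C@@H]3[C@H]1C[C@@H]2C(C)C | intermediate
18 | phenylmagnesium bromide | Br[Mg]c1ccccc1 | starting material
19 | benzylic triol: δ-carbon bears CH(OH)–CH(OH)Ph, γ-carbon bears OH (benzylic epimers) | CC1=C[C@@H]2[C@@H]3[C@@H](OC)O[C@@H]([C@H](O)C(O)c4ccccc4)[C@@H](O)[C@@H]3[C@H]1C[C@@H]2C(C)C | intermediate
20 | 2-phenyl-3-hydroxytetrahydrofuran methyl acetal, phenyl trans to hydroxyl (not isolated) | CC1=C[C@@H]2[C@@H]3[C@@H](OC)O[C@H]4[C@H](O)[C@@H](c5ccccc5)O[C@H]4[C@@H]3[C@H]1C[C@@H]2C(C)C | intermediate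
21 | phenyltetrahydrofuran lactol (anomeric mixture) | CC1=C[C@@H]2[C@@H]3C(O)O[C@H]4[C@H](O)[C@@H](c5ccccc5)O[C@H]4[C@@H]3[C@H]1C[C@@H]2C(C)C | intermediate
22 | CNP0249919.1 | CC1=C[C@@H]2[C@@H]3C(=O)O[C@H]4[C@H](O)[C@@H](c5ccccc5)O[C@H]4[C@@H]3[C@H]1C[C@@H]2C(C)C | target

**Step count and risks**

Total steps: 13. Longest linear sequence: 13 steps (1 and 2 to 22).

1. Step 12 (benzylic cycloetherification). The benzylic alcohol may ionise slowly because of the neighbouring hydroxyl, a 1,2-hydride shift or acid-induced rearrangement of the trisubstituted alkene may compete, and the ring closure may not be cleanly trans. Fallback: set out from 16 and return at 22, closing no ring but reducing an oxocarbenium ion instead. Silylation (TBSOTf, 2,6-lutidine) would give the tert-butyldimethylsilyl ether F1. PhLi (1.1 equiv, THF, −78 °C) would add once to the γ-lactone to give the phenyl hemiketal F2. AcOH/THF/H2O would hydrolyse the methyl acetal to the bis-lactol F3. Ag2CO3 on Celite would oxidise only the aldehyde-derived lactol, giving the lactone hemiketal F4. Et3SiH/BF3·OEt2 (CH2Cl2, −78 → −40 °C) would reduce the phenyl-stabilised oxocarbenium ion with hydride delivered to the convex face, giving the silyl ether of the target F5. HF·pyridine would then release 22.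

2. Step 9 (enolate hydroxylation). The enolate may expel the ring oxygen from the δ-carbon (ring opening to a butenolide), or the oxidant may attack with poor face selectivity. Fallback: set out from 11 and return at 16, bringing in the oxygen by displacement instead of enolate oxidation. Bu3SnH (1.05 equiv)/AIBN would remove one chlorine, hydrogen arriving on the convex face, to give the endo-chlorocyclobutanone F6. H2O2/AcOH would give the α-chloro γ-lactone F7. CsOAc with 18-crown-6 in DMF would displace chloride from the convex face with inversion to give the α-acetoxy γ-lactone F8. HCl in MeOH would then exchange the anomeric acetate for methoxy and cleave the ester, giving 16.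

3. Step 1 (Diels–Alder). The unactivated lactone may react sluggishly, the Lewis acid may isomerise or oligomerise the diene, and regio- or endo-selectivity may be incomplete. Fallback: set out from 2 and return at 3 with a halogen-activated dienophile. Br2 in CH2Cl2 would give 3,4-dibromotetrahydro-2H-pyran-2-one F9, and Et3N would eliminate HBr to 3-bromo-5,6-dihydro-2H-pyran-2-one F10. Cycloaddition of this more reactive dienophile with 1 would give the α-bromo Diels–Alder lactone F11 (carbonyl endo, bromine exo). Bu3SnH/AIBN would replace bromine by hydrogen from the exo face, giving the cis-fused lactone 3.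

**Further compounds**

F1 | step 12 | tert-butyldimethylsilyl ether of 16 | CC1=C[C@@H]2[C@@H]3[C@@H](OC)O[C@H]4[C@H](O[Si](C)(C)C(C)(C)C)C(=O)O[C@H]4[C@@H]3[C@H]1C[C@@H]2C(C)C
F2 | step 12 | phenyl hemiketal | CC1=C[C@@H]2[C@@H]3[C@@H](OC)O[C@H]4[C@H](O[Si](C)(C)C(C)(C)C)C(O)(c5ccccc5)O[C@H]4[C@@H]3[C@H]1C[C@@H]2C(C)C
F3 | step 12 | bis-lactol | CC1=C[C@@H]2[C@@H]3C(O)O[C@H]4[C@H](O[Si](C)(C)C(C)(C)C)C(O)(c5ccccc5)O[C@H]4[C@@H]3[C@H]1C[C@@H]2C(C)C
F4 | step 12 | lactone hemiketal | CC1=C[C@@H]2[C@@H]3C(=O)O[C@H]4[C@H](O[Si](C)(C)C(C)(C)C)C(O)(c5ccccc5)O[C@H]4[C@@H]3[C@H]1C[C@@H]2C(C)C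
F5 | step 12 | tert-butyldimethylsilyl ether of 22 | CC1=C[C@@H]2[C@@H]3C(=O)O[C@H]4[C@H](O[Si](C)(C)C(C)(C)C)[C@@H](c5ccccc5)O[C@H]4[C@@H]3[C@H]1C[C@@H]2C(C)C
F6 | step 9 | endo-chlorocyclobutanone | CC1=C[C@@H]2[C@@H]3[C@H](OC(C)=O)O[C@@H]4[C@@H](C(=O)[C@@H]4Cl)[C@@H]3[C@H]1C[C@@H]2C(C)C
F7 | step 9 | α-chloro γ-lactone | CC1=C[C@@H]2[C@@H]3[C@H](OC(C)=O)O[C@H]4[C@@H](Cl)C(=O)O[C@H]4[C@@H]3[C@H]1C[C@@H]2C(C)C
F8 | step 9 | α-acetoxy γ-lactone | CC1=C[C@@H]2[C@@H]3[C@H](OC(C)=O)O[C@H]4[C@H](OC(C)=O)C(=O)O[C@H]4[C@@H]3[C@H]1C[C@@H]2C(C)C
F9 | step 1 | 3,4-dibromotetrahydro-2H-pyran-2-one | O=C1OCCC(Br)C1Br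
F10 | step 1 | 3-bromo-5,6-dihydro-2H-pyran-2-one | O=C1OCCC=C1Br
F11 | step 1 | α-bromo Diels–Alder lactone | CC1=C[C@@H]2[C@]3(Br)C(=O)OCC[C@@H]3[C@H]1C[C@@H]2C(C)C
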